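- birch: starting material 0.014 M; reagent 0.0154 M; second substrate 7 mM; free catalyst 0.13 mM; impurity 26 µM; the very flask that is asked about, followed so far
- flask: starting material 0.014 M; reagent 0.0154 M; second substrate 7.00 mM; free catalyst 0.13 mM; impurity 26 µM; time 2.0 min

birch run (percent of the starting material charged)

| time / s | target / % | starting material / % |
|---|---|---|
| 10.0 | 44.6 | 55.8 |
| 20.0 | 57.4 | 43.1 |
| 40.0 | 66.2 | 34.3 |

(each reading ± 0.5 percentage points)

- steps that have been proposed: free catalyst + impurity -> spent catalyst; second substrate + reagent + free catalyst -> free catalyst + second product; starting material + reagent + free catalyst -> free catalyst + target

- amount of target in percent of the starting material charged, at 12 s, 40 s and 2.0 min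

1. I began from the slowing of the birch run, which is this flask followed so far: target read 44.6% after the first 10.0 s but gained 8.8 percentage points in the last 20.0 s.

2. In the proposed steps, starting material and second substrate each take one reagent on free catalyst, while impurity, charged at 20.0% of the catalyst, removes free catalyst. When I divided the two substrate rates, time, reagent and catalyst cancelled, so in this flask, with impurity charged below the catalyst, I expected impurity to move the clock but not the stopping point.

3. Reagent, at 15.4 mM, was less than the 21.0 mM of the two substrates together, which made it the limiting reagent. I called the reagent charge divided by the summed substrate charges the reagent coverage, 73.3%: the share of the substrate that reagent can convert. With equal constants, both substrates lose the same share, so target stops at the coverage.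

4. I tested this on the reading at 40.0 s, 66.2%, which lay below the coverage. But second substrate was not read, so equal constants stayed untested, and the coverage carries no clock. I committed to about 73.3% at 2.0 min and kept the reading for 40 s.

5. The forecast gave 47.8%, 66.1% and 72.2%, ending 1.1 points below my figure: “If the second substrate is faster, the plateau is lower.”

    free catalyst + impurity → spent catalyst (k = 1.50 × 10⁶ M⁻¹ s⁻¹)
    second substrate + reagent + free catalyst → free catalyst + second product (k = 73000 M⁻² s⁻¹)
    starting material + reagent + free catalyst → free catalyst + target (k = 61000 M⁻² s⁻¹)

The flask gave 47.9%, 66.0% and 71.0%, the last 2.3 points below the coverage. At 2.00 min this flask held 23% of its second substrate against 29% of its starting material, with 0.30% of the reagent left. Twice the impurity changes neither charge in the coverage, which stays 73.3%, and that second flask gave 70.6% target.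

The data are calculated on assumed constants; scatter was added.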